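**Strategy.** The route rests on disconnecting O1–C5 of the tetrahydrofuran ring. It exploits the fact that C5 is an unsubstituted methylene on O1 and C4 carries only the benzyl group, so that C4–C5 can be a terminal alkyne. Gold-catalysed alkyne oxidation converts an anti homopropargylic alcohol in one operation into the trans tetrahydrofuran-4-one, closing the ring and leaving C4 as a ketone handle for the benzyl group. The precursor holds the C2 aryl carbinol, the C3 silyloxymethyl arm and the ethynyl group, with C2 and C3 set beforehand by chirality-transferring propargylation of veratraldehyde; methylenation, hydroboration/Suzuki coupling, desilylation and angeloylation finish the synthesis.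

Key step: step 7

Remark: atoms are numbered as in the target (O1, C2 aryl, C3 CH2O arm, C4 benzyl, C5 CH2), also in acyclic compounds; the facial sense of step 3 is assumed to follow that of 4-silylbut-3-yn-2-ones, the alkynyl group taking the aryl-like site.

**Step 1**
Reactants: 1 trimethylsilylacetylene; 2 (tert-butyldimethylsilyloxy)acetaldehyde
Product: 4 rac-1-(tert-butyldimethylsilyloxy)-4-(trimethylsilyl)but-3-yn-2-ol, via lithium trimethylsilylacetylide 3 (not isolated)
Conditions: n-BuLi, THF, −78 °C; then 2, −78 → 0 °C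
Reagents that add atoms: n-butyllithium, [Li]CCCC (its lithium is held in 3 only)
Why: Acetylide 1,2-addition of the lithiated alkyne to an unhindered aldehyde should give the racemic propargylic alcohol, whose stereocentre is erased in step 2.

**Step 2**
Reactants: 4 rac-1-(tert-butyldimethylsilyloxy)-4-(trimethylsilyl)but-3-yn-2-ol
Product: 5 1-(tert-butyldimethylsilyloxy)-4-(trimethylsilyl)but-3-yn-2-one
Conditions: Dess–Martin periodinane, CH2Cl2, 0 °C → rt
Reagents that add atoms: none
Why: Dess–Martin oxidation of a secondary propargylic alcohol is mild and near-neutral, so both silyl groups and the base-sensitive ynone should survive.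

**Step 3**
Reactants: 5 1-(tert-butyldimethylsilyloxy)-4-(trimethylsilyl)but-3-yn-2-one
Product: 6 (S)-1-(tert-butyldimethylsilyloxy)-4-(trimethylsilyl)but-3-yn-2-ol
Conditions: Ru[(R,R)-TsDPEN](p-cymene) (1 mol %), i-PrOH, rt
Reagents that add atoms: none
Why: In this Noyori asymmetric transfer hydrogenation the alkynyl group should occupy the aryl-like site of the Ru–H/N–H transition state, so the (R,R)-catalyst should set the carbinol as (S) (S because CH2OSi outranks the alkynyl carbon), and the base-free catalyst spares the ynone.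

**Step 4**
Reactants: 6 (S)-1-(tert-butyldimethylsilyloxy)-4-(trimethylsilyl)but-3-yn-2-ol
Product: 7 (S)-1-(tert-butyldimethylsilyloxy)-4-(trimethylsilyl)but-3-yn-2-yl methanesulfonate
Conditions: MsCl, Et3N, CH2Cl2, −78 °C
Reagents that add atoms: methanesulfonyl chloride, CS(=O)(=O)Cl
Why: O-Sulfonylation of the secondary alcohol does not touch the C–O stereocentre, so the (S)-mesylate should form with retention.

**Step 5**
Reactants: 7 (S)-1-(tert-butyldimethylsilyloxy)-4-(trimethylsilyl)but-3-yn-2-yl methanesulfonate; 8 3,4-dimethoxybenzaldehyde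
Product: 10 (1S,2R)-2-[(tert-butyldimethylsilyloxy)methyl]-1-(3,4-dimethoxyphenyl)-4-(trimethylsilyl)but-3-yn-1-ol (anti), via allenyl(ethyl)zinc 9 (not isolated)
Conditions: Pd(OAc)2 (5 mol %), PPh3 (5 mol %), Et2Zn (3 equiv), THF, −78 → −20 °C
Reagents that add atoms: diethylzinc, CC[Zn]CC (its ethylzinc unit is held in 9 only)
Why: In this Marshall propargylation zerovalent palladium ionises the mesylate by anti SN2' attack, transmetalation gives the configurationally defined allenylzinc 9, and its SE2' addition through a cyclic transition state (aryl group turned away from the silyloxymethyl substituent) should transfer the mesylate chirality to C3 (R) and set the carbinol C2 (S) anti to it; the minor syn isomer differs at C2 and has to be removed by chromatography here, because C3 becomes epimerisable after step 7.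

**Step 6**
Reactants: 10 (1S,2R)-2-[(tert-butyldimethylsilyloxy)methyl]-1-(3,4-dimethoxyphenyl)-4-(trimethylsilyl)but-3-yn-1-ol
Product: 11 (1S,2R)-2-[(tert-butyldimethylsilyloxy)methyl]-1-(3,4-dimethoxyphenyl)but-3-yn-1-ol
Conditions: K2CO3 (0.2 equiv), MeOH, rt
Reagents that add atoms: none
Why: Base-catalysed methanolysis (protodesilylation) should cleave only the alkynyl C–Si bond, the O-TBS ether and both stereocentres being inert to K2CO3 in methanol.

**Step 7**
Reactants: 11 (1S,2R)-2-[(tert-butyldimethylsilyloxy)methyl]-1-(3,4-dimethoxyphenyl)but-3-yn-1-ol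
Product: 12 (4R,5S)-4-[(tert-butyldimethylsilyloxy)methyl]-5-(3,4-dimethoxyphenyl)dihydrofuran-3(2H)-one (trans)
Conditions: Ph3PAuNTf2 (5 mol %), 8-methylquinoline N-oxide (1.5 equiv), 4 Å MS, ClCH2CH2Cl, rt
Reagents that add atoms: 8-methylquinoline N-oxide, Cc1cccc2ccc[n+]([O-])c12
Why: Monovalent gold π-activates the terminal alkyne, the N-oxide oxygen adds to the internal carbon C4 and N–O cleavage releases 8-methylquinoline to leave an α-oxo gold carbene at C5, which the C2 hydroxyl attacks, protodeauration completing a formal O–H insertion that forms O1–C5. The closest known reaction type is the gold-catalysed oxidative cyclisation of homopropargylic alcohols to dihydrofuran-3(2H)-ones. The one ring (O1–C2–C3–C4–C5) closes by attack of oxygen on the carbene carbon with the Au=C5 bond outside the ring, a 5-exo-type closure. No stereocentre is created: C2 and C3 take no part in bond making and are carried over from 11 as the trans pair, the acid-free and non-basic medium avoiding enolisation toward C3. The step needs oxygen transfer to the internal alkyne carbon, secured by the alkyne being terminal, and capture of the carbene by the C2 hydroxyl in preference to the electron-rich arene, the silyl ether oxygen or a second N-oxide, secured by the free hydroxyl being the only strong nucleophile placed for five-membered closure and by masking the other homopropargylic oxygen as its TBS ether. The hindered 8-methylquinoline should not sequester the catalyst, so no strong acid is needed and the benzylic carbinol and TBS ether are spared.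

**Step 8**
Reactants: 12 (4R,5S)-4-[(tert-butyldimethylsilyloxy)methyl]-5-(3,4-dimethoxyphenyl)dihydrofuran-3(2H)-one
Product: 13 tert-butyl{[(2S,3R)-2-(3,4-dimethoxyphenyl)-4-methylenetetrahydrofuran-3-yl]methoxy}dimethylsilane
Conditions: Ph3PCH3Br (2.0 equiv), KOtBu (1.8 equiv), THF, 0 °C → rt
Reagents that add atoms: methyltriphenylphosphonium bromide, C[P+](c1ccccc1)(c1ccccc1)c1ccccc1.[Br-]
Why: Wittig methylenation with the non-stabilised ylide should convert the C4 ketone into the exocyclic alkene, the deficit of base limiting enolisation and any equilibration at C3 favouring the trans arrangement already present.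

**Step 9**
Reactants: 13 tert-butyl{[(2S,3R)-2-(3,4-dimethoxyphenyl)-4-methylenetetrahydrofuran-3-yl]methoxy}dimethylsilane; 14 4-bromo-1,2-dimethoxybenzene
Product: 16 tert-butyl{[(2S,3R,4R)-4-(3,4-dimethoxybenzyl)-2-(3,4-dimethoxyphenyl)tetrahydrofuran-3-yl]methoxy}dimethylsilane, via B-alkyl-9-BBN borane 15 (not isolated)
Conditions: 9-BBN, THF, 0 °C → rt; then 14, Pd(dppf)Cl2 (5 mol %), aq. K3PO4, THF/DMF, 60 °C
Reagents that add atoms: 9-borabicyclo[3.3.1]nonane, [H]B1C2CCCC1CCC2 (its boron and cage are held in 15 only; 16 keeps only the hydrogen)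
Why: In this hydroboration/B-alkyl Suzuki–Miyaura sequence 9-BBN should place boron on the terminal carbon and deliver hydrogen to C4 from the face opposite the adjacent C3 silyloxymethyl arm, which makes C4 (R) with its CH2 group cis to that arm, and the primary alkylborane is then cross-coupled with the aryl bromide without touching C4.

**Step 10**
Reactants: 16 tert-butyl{[(2S,3R,4R)-4-(3,4-dimethoxybenzyl)-2-(3,4-dimethoxyphenyl)tetrahydrofuran-3-yl]methoxy}dimethylsilane
Product: 17 [(2S,3R,4R)-4-(3,4-dimethoxybenzyl)-2-(3,4-dimethoxyphenyl)tetrahydrofuran-3-yl]methanol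
Conditions: TBAF, THF, 0 °C → rt
Reagents that add atoms: none
Why: Fluoride-mediated desilylation of the primary TBS ether, driven by the Si–F bond, should leave the aryl ethers, the ring and all three stereocentres untouched.

**Step 11**
Reactants: 17 [(2S,3R,4R)-4-(3,4-dimethoxybenzyl)-2-(3,4-dimethoxyphenyl)tetrahydrofuran-3-yl]methanol; 18 angelic acid ((Z)-2-methylbut-2-enoic acid)
Product: 19 leoligin, [(2S,3R,4R)-4-(3,4-dimethoxybenzyl)-2-(3,4-dimethoxyphenyl)tetrahydrofuran-3-yl]methyl (Z)-2-methylbut-2-enoate
Conditions: PPh3, DIAD, THF, 0 °C → rt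
Reagents that add atoms: none
Why: In this Mitsunobu esterification the primary alcohol is activated as its alkoxyphosphonium ion and displaced by angelate at CH2, so the acid is never activated at its carbonyl, the (Z)-alkene should not isomerise to the tiglate, and no stereocentre is involved.

**Compound list**
1 | trimethylsilylacetylene | C#C[Si](C)(C)C | starting material
2 | (tert-butyldimethylsilyloxy)acetaldehyde | CC(C)(C)[Si](C)(C)OCC=O | starting material
3 | lithium (trimethylsilyl)acetylide | [Li]C#C[Si](C)(C)C | intermediate (not isolated)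
4 | rac-1-(tert-butyldimethylsilyloxy)-4-(trimethylsilyl)but-3-yn-2-ol | CC(C)(C)[Si](C)(C)OCC(O)C#C[Si](C)(C)C | intermediate
5 | 1-(tert-butyldimethylsilyloxy)-4-(trimethylsilyl)but-3-yn-2-one | CC(C)(C)[Si](C)(C)OCC(=O)C#C[Si](C)(C)C | intermediate
6 | (S)-1-(tert-butyldimethylsilyloxy)-4-(trimethylsilyl)but-3-yn-2-ol | CC(C)(C)[Si](C)(C)OC[C@@H](O)C#C[Si](C)(C)C | intermediate
7 | (S)-1-(tert-butyldimethylsilyloxy)-4-(trimethylsilyl)but-3-yn-2-yl methanesulfonate | CC(C)(C)[Si](C)(C)OC[C@@H](OS(C)(=O)=O)C#C[Si](C)(C)C | intermediate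
8 | 3,4-dimethoxybenzaldehyde | COc1ccc(C=O)cc1OC | starting material
9 | (aS)-[4-(tert-butyldimethylsilyloxy)-1-(trimethylsilyl)buta-1,2-dien-1-yl](ethyl)zinc | CC[Zn]C([Si](C)(C)C)=[C@@]=C([H])CO[Si](C)(C)C(C)(C)C | intermediate (not isolated)
10 | (1S,2R)-2-[(tert-butyldimethylsilyloxy)methyl]-1-(3,4-dimethoxyphenyl)-4-(trimethylsilyl)but-3-yn-1-ol | CC(C)(C)[Si](C)(C)OC[C@@H](C#C[Si](C)(C)C)[C@H](O)c1ccc(OC)c(OC)c1 | intermediate
11 | (1S,2R)-2-[(tert-butyldimethylsilyloxy)methyl]-1-(3,4-dimethoxyphenyl)but-3-yn-1-ol | CC(C)(C)[Si](C)(C)OC[C@@H](C#C)[C@H](O)c1ccc(OC)c(OC)c1 | intermediate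
12 | (4R,5S)-4-[(tert-butyldimethylsilyloxy)methyl]-5-(3,4-dimethoxyphenyl)dihydrofuran-3(2H)-one | CC(C)(C)[Si](C)(C)OC[C@H]1C(=O)CO[C@@H]1c1ccc(OC)c(OC)c1 | intermediate
13 | tert-butyl{[(2S,3R)-2-(3,4-dimethoxyphenyl)-4-methylenetetrahydrofuran-3-yl]methoxy}dimethylsilane | CC(C)(C)[Si](C)(C)OC[C@H]1C(=C)CO[C@@H]1c1ccc(OC)c(OC)c1 | intermediate
14 | 4-bromo-1,2-dimethoxybenzene | COc1ccc(Br)cc1OC | starting material
15 | 9-{[(3R,4R,5S)-4-[(tert-butyldimethylsilyloxy)methyl]-5-(3,4-dimethoxyphenyl)tetrahydrofuran-3-yl]methyl}-9-borabicyclo[3.3.1]nonane | CC(C)(C)[Si](C)(C)OC[C@H]1[C@@H](CB2C3CCCC2CCC3)CO[C@@H]1c1ccc(OC)c(OC)c1 | intermediate (not isolated)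
16 | tert-butyl{[(2S,3R,4R)-4-(3,4-dimethoxybenzyl)-2-(3,4-dimethoxyphenyl)tetrahydrofuran-3-yl]methoxy}dimethylsilane | CC(C)(C)[Si](C)(C)OC[C@H]1[C@@H](Cc2ccc(OC)c(OC)c2)CO[C@@H]1c1ccc(OC)c(OC)c1 | intermediate
17 | [(2S,3R,4R)-4-(3,4-dimethoxybenzyl)-2-(3,4-dimethoxyphenyl)tetrahydrofuran-3-yl]methanol | OC[C@H]1[C@@H](Cc2ccc(OC)c(OC)c2)CO[C@@H]1c1ccc(OC)c(OC)c1 | intermediate
18 | angelic acid, (Z)-2-methylbut-2-enoic acid | C/C=C(/C)C(=O)O | starting material
19 | leoligin | C/C=C(/C)C(=O)OC[C@H]1[C@@H](Cc2ccc(OC)c(OC)c2)CO[C@@H]1c1ccc(OC)c(OC)c1 | target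

**Step count.** Total: 11 steps. Longest linear sequence: 11 steps (2 → 19); compounds 1, 8, 14 and 18 enter as purchased partners.

**Steps most likely to fail**

Step 7. The carbene may be diverted before the hydroxyl captures it: attack by the dimethoxyphenyl ring, a second oxygen transfer, or sequestration of the catalyst by the quinoline. The fallback sets out from 11. A molybdenum-vinylidene endo-cycloisomerisation (Mo(CO)6, Et3N, Et2O, hν) closes the same O1–C5 bond and should give tert-butyl{[(2S,3R)-2-(3,4-dimethoxyphenyl)-2,3-dihydrofuran-3-yl]methoxy}dimethylsilane F1. Hydroboration–oxidation of this enol ether (BH3·THF; then NaOH, H2O2) places the hydroxyl on C4 and should give (4S,5S)-4-[(tert-butyldimethylsilyloxy)methyl]-5-(3,4-dimethoxyphenyl)tetrahydrofuran-3-ol F2 as carbinol epimers. Dess–Martin oxidation of either epimer comes back to the route at 12.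

Step 5. Discrimination between the two aldehyde faces may be poor with an aromatic aldehyde. The allenylzinc may also partly racemise, transfer an ethyl group, or lose silanolate by β-elimination through its propargyl tautomer. The fallback sets out from 6. Acylation with methyl chloroformate (pyridine, CH2Cl2) gives (S)-1-(tert-butyldimethylsilyloxy)-4-(trimethylsilyl)but-3-yn-2-yl methyl carbonate F3. Copper-catalysed anti SN2' borylation (B2pin2, CuOtBu, Xantphos, THF) should give the isolable, configurationally stable 2-[(aR)-4-(tert-butyldimethylsilyloxy)-1-(trimethylsilyl)buta-1,2-dien-1-yl]-4,4,5,5-tetramethyl-1,3,2-dioxaborolane F4. This adds to 8 without a catalyst through a closed six-membered transition state (toluene, rt → 60 °C), and aqueous work-up comes back to the route at 10.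

Step 8. The ylide may act as a base and enolise the ketone toward C5 or C3. That would stall the olefination and could expel the silyloxy group by β-elimination. The fallback sets out from 12 and is a two-stage Peterson olefination. The weakly basic organocerium reagent from Me3SiCH2MgCl and CeCl3 (THF, −78 °C) adds to the ketone to give (4R,5S)-4-[(tert-butyldimethylsilyloxy)methyl]-5-(3,4-dimethoxyphenyl)-3-[(trimethylsilyl)methyl]tetrahydrofuran-3-ol F5 (either carbinol epimer). KH in THF then triggers syn-elimination of silanolate and comes back to the route at 13.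

**Further compounds**
F1 | step 7 | tert-butyl{[(2S,3R)-2-(3,4-dimethoxyphenyl)-2,3-dihydrofuran-3-yl]methoxy}dimethylsilane | CC(C)(C)[Si](C)(C)OC[C@H]1C=CO[C@@H]1c1ccc(OC)c(OC)c1
F2 | step 7 | (4S,5S)-4-[(tert-butyldimethylsilyloxy)methyl]-5-(3,4-dimethoxyphenyl)tetrahydrofuran-3-ol (carbinol epimers) | CC(C)(C)[Si](C)(C)OC[C@H]1C(O)CO[C@@H]1c1ccc(OC)c(OC)c1
F3 | step 5 | (S)-1-(tert-butyldimethylsilyloxy)-4-(trimethylsilyl)but-3-yn-2-yl methyl carbonate | CC(C)(C)[Si](C)(C)OC[C@@H](OC(=O)OC)C#C[Si](C)(C)C
F4 | step 5 | 2-[(aR)-4-(tert-butyldimethylsilyloxy)-1-(trimethylsilyl)buta-1,2-dien-1-yl]-4,4,5,5-tetramethyl-1,3,2-dioxaborolane | CC1(C)OB(OC1(C)C)C([Si](C)(C)C)=[C@@]=C([H])CO[Si](C)(C)C(C)(C)C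
F5 | step 8 | (4R,5S)-4-[(tert-butyldimethylsilyloxy)methyl]-5-(3,4-dimethoxyphenyl)-3-[(trimethylsilyl)methyl]tetrahydrofuran-3-ol (carbinol epimers) | CC(C)(C)[Si](C)(C)OC[C@H]1C(O)(C[Si](C)(C)C)CO[C@@H]1c1ccc(OC)c(OC)c1
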